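Ring B carries its hydroxyl at C1, the ether oxygen at C2 and bromines at C3 and C5. It is not built by substitution on a phenol but assembled from two pieces. The C3(Br)–C4(H)–C5(Br)–C6(H) strip is the C3–C6 diene of 3,5-dibromo-2-pyrone. The adjacent oxygenated carbons C2 and C1 are the two carbons of an alkyne that already bears the ring A aryloxy group (3,5-dibromo-2-methoxyphenoxy) and a pinacolboryl group. One thermal cycloaddition with loss of CO2 creates ring B, sets both bromines meta to the latent hydroxyl and leaves the diaryl ether oxygen free of any aryl coupling. Oxidation of the C–B bond then reveals the C1 hydroxyl.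

Key step: step 7

Remark: the target has no stereocentre; the dibromoethyl ether of step 4 and the bridged lactone of step 7 are racemic and lose their stereocentres within the same step, and the bromovinyl ether is drawn as the Z isomer expected to predominate.

Step 1
Reactants: 1 3,5-dibromosalicylaldehyde
Product: 2 3,5-dibromo-2-methoxybenzaldehyde
Conditions: MeI, K2CO3, DMF, rt
Reagents that add atoms: iodomethane, CI
Why: Williamson O-methylation of the acidic salicylaldehyde phenol with iodomethane under carbonate base is routine and leaves the aldehyde and both C–Br bonds untouched.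

Step 2
Reactants: 2 3,5-dibromo-2-methoxybenzaldehyde
Product: 4 3,5-dibromo-2-methoxyphenol, via aryl formate 3 (not isolated)
Conditions: mCPBA, CH2Cl2, 40 °C; then K2CO3 (cat.), MeOH, rt
Reagents that add atoms: 3-chloroperoxybenzoic acid, OOC(=O)c1cccc(Cl)c1
Why: Baeyer–Villiger oxidation of an ortho-alkoxybenzaldehyde proceeds by migration of the oxygen-substituted aryl group to give formate 3, and methanolysis (transesterification) of the formate frees the phenol, so that the ether oxygen of ring A replaces the formyl carbon while the methoxy group and the bromines stay in place.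

Step 3
Reactants: 4 3,5-dibromo-2-methoxyphenol; 5 vinyl acetate
Product: 6 1,5-dibromo-3-(ethenyloxy)-2-methoxybenzene
Conditions: [IrCl(cod)]2 (1 mol %; cod = cycloocta-1,5-diene), Na2CO3 (0.6 equiv), toluene, 100 °C
Reagents that add atoms: none
Why: Iridium-catalysed transfer vinylation of phenols with vinyl acetate (addition of the phenoxide to the coordinated vinyl ester followed by loss of acetate) is established chemistry that needs no phosphine ligand and should not insert into the aryl C–Br bonds.

Step 4
Reactants: 6 1,5-dibromo-3-(ethenyloxy)-2-methoxybenzene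
Product: 8 1,5-dibromo-3-{[(Z)-2-bromoethenyl]oxy}-2-methoxybenzene, via dibromoethyl ether 7 (not isolated)
Conditions: Br2 (1.0 equiv), CH2Cl2, –78 °C; then i-Pr2NEt, –78 → 40 °C
Reagents that add atoms: bromine, BrBr
Why: Electrophilic addition of Br2 to the electron-rich enol ether double bond at –78 °C should be much faster than substitution on the deactivated ring A, and amine-promoted dehydrobromination of the α-bromo ether 7 (loss of the labile bromide next to oxygen and a β-proton) is the classical route to 2-bromovinyl ethers, the Z isomer being expected to predominate.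

Step 5
Reactants: 8 1,5-dibromo-3-{[(Z)-2-bromoethenyl]oxy}-2-methoxybenzene; 9 2-isopropoxy-4,4,5,5-tetramethyl-1,3,2-dioxaborolane
Product: 13 2-[(3,5-dibromo-2-methoxyphenoxy)ethynyl]-4,4,5,5-tetramethyl-1,3,2-dioxaborolane, via terminal ynol ether 10 (not isolated), via sodium acetylide 11 (not isolated), via sodium borate complex 12 (not isolated)
Conditions: NaN(SiMe3)2 (2.1 equiv), THF, –78 → 0 °C; 9 (1.1 equiv), –78 °C; HCl (1.1 equiv, Et2O), –78 °C → rt; filtration under argon, crude 13 used directly
Reagents that add atoms: none
Why: Anti-periplanar β-elimination of HBr from the Z-bromovinyl ether by NaN(SiMe3)2, a base that unlike an alkyllithium cannot exchange with the aryl bromides, should give ynol ether 10 and at once its acetylide 11, and capture of 11 by the alkoxyboronate 9 followed by protonolysis of borate 12 with one equivalent of anhydrous HCl is the standard electrophilic borylation of metal acetylides.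

Step 6
Reactants: 14 coumalic acid
Product: 15 3,5-dibromo-2H-pyran-2-one
Conditions: NBS (2.5 equiv), LiOAc (0.2 equiv), MeCN/H2O, rt
Reagents that add atoms: N-bromosuccinimide, O=C1CCC(=O)N1Br
Why: Bromodecarboxylation (Hunsdiecker-type ipso substitution of the C5 carboxylate by electrophilic bromine) followed by electrophilic bromination at the nucleophilic C3 of the pyrone is a known one-flask conversion of coumalic acid into the 3,5-dibromopyrone.

Step 7
Reactants: 13 2-[(3,5-dibromo-2-methoxyphenoxy)ethynyl]-4,4,5,5-tetramethyl-1,3,2-dioxaborolane; 15 3,5-dibromo-2H-pyran-2-one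
Product: 17 2-[3,5-dibromo-2-(3,5-dibromo-2-methoxyphenoxy)phenyl]-4,4,5,5-tetramethyl-1,3,2-dioxaborolane, via bridged lactone 16 (not isolated)
Conditions: 15 (1.5 equiv), toluene, 120 °C, sealed tube, argon
Reagents that add atoms: none
Why: The electron-poor diene C3=C4–C5=C6 of pyrone 15 and the push–pull triple bond of 13 should combine in an asynchronous inverse-electron-demand Diels–Alder addition that joins pyrone C3 to the aryloxy-bearing alkyne carbon and pyrone C6 to the boron-bearing carbon (the C3–C2 and C6–C1 bonds of ring B) to give the bridged lactone 16, which expels CO2 by retro-Diels–Alder cycloreversion at the reaction temperature and thereby aromatises to 17. The closest known reaction type is the cycloaddition/decarboxylation of 2-pyrones with alkynylboronates to arylboronates, together with the regioselective cycloadditions of 3,5-dibromo-2-pyrone with enol ethers, in which the oxygen-bearing dienophile carbon bonds to C3. Ring B is closed by an intermolecular [4+2] annulation (two σ bonds formed suprafacially through a six-membered transition state) rather than by cyclisation of a chain, and the CO2 bridge of 16 is then cut so that only the benzene ring remains. No stereocentre is created in 17; the two bridgehead centres of 16 form as a racemate and are erased on loss of CO2. The step needs one orientation, boron-bearing carbon to pyrone C6 and aryloxy-bearing carbon to pyrone C3: donation from the ynol ether oxygen, reinforced by the vacant p orbital on boron, puts the larger HOMO coefficient on the boron-bearing carbon, which therefore attacks C6, the diene terminus with the larger LUMO coefficient, and the bulky boronate also avoids the brominated C3. Because neither metal nor base is present, the four C–Br bonds, the methyl ether and the C–B bond should pass unchanged.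

Step 8
Reactants: 17 2-[3,5-dibromo-2-(3,5-dibromo-2-methoxyphenoxy)phenyl]-4,4,5,5-tetramethyl-1,3,2-dioxaborolane
Product: 18 3,5-dibromo-2-(3,5-dibromo-2-methoxyphenoxy)phenol
Conditions: H2O2 (30% aq.), NaOH (aq.), THF, 0 °C → rt
Reagents that add atoms: hydrogen peroxide, OO
Why: Oxidation of the arylboronate with alkaline hydrogen peroxide (addition of hydroperoxide to boron, 1,2-shift of the aryl group from boron to oxygen, hydrolysis of the borate ester) replaces C–B by C–OH at C1 of ring B without touching the aryl bromides, the methyl ether or the diaryl ether.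

Compound list
1 | 3,5-dibromosalicylaldehyde (3,5-dibromo-2-hydroxybenzaldehyde) | O=Cc1cc(Br)cc(Br)c1O | starting material
2 | 3,5-dibromo-2-methoxybenzaldehyde | COc1c(Br)cc(Br)cc1C=O | intermediate
3 | 3,5-dibromo-2-methoxyphenyl formate | COc1c(Br)cc(Br)cc1OC=O | intermediate
4 | 3,5-dibromo-2-methoxyphenol | COc1c(Br)cc(Br)cc1O | intermediate
5 | vinyl acetate | CC(=O)OC=C | starting material
6 | 1,5-dibromo-3-(ethenyloxy)-2-methoxybenzene | COc1c(Br)cc(Br)cc1OC=C | intermediate
7 | 1,5-dibromo-3-(1,2-dibromoethoxy)-2-methoxybenzene (racemic) | COc1c(Br)cc(Br)cc1OC(Br)CBr | intermediate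
8 | 1,5-dibromo-3-{[(Z)-2-bromoethenyl]oxy}-2-methoxybenzene | COc1c(Br)cc(Br)cc1O/C=C\Br | intermediate
9 | 2-isopropoxy-4,4,5,5-tetramethyl-1,3,2-dioxaborolane | CC(C)OB1OC(C)(C)C(C)(C)O1 | starting material
10 | 1,5-dibromo-3-(ethynyloxy)-2-methoxybenzene | COc1c(Br)cc(Br)cc1OC#C | intermediate
11 | sodium 2-(3,5-dibromo-2-methoxyphenoxy)ethyn-1-ide | COc1c(Br)cc(Br)cc1OC#[C-].[Na+] | intermediate
12 | sodium [(3,5-dibromo-2-methoxyphenoxy)ethynyl](isopropoxy)(pinacolato)borate | [Na+].COc1c(Br)cc(Br)cc1OC#C[B-]1(OC(C)C)OC(C)(C)C(C)(C)O1 | intermediate
13 | 2-[(3,5-dibromo-2-methoxyphenoxy)ethynyl]-4,4,5,5-tetramethyl-1,3,2-dioxaborolane | COc1c(Br)cc(Br)cc1OC#CB1OC(C)(C)C(C)(C)O1 | intermediate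
14 | coumalic acid (2-oxo-2H-pyran-5-carboxylic acid) | O=C(O)C1=COC(=O)C=C1 | starting material
15 | 3,5-dibromo-2H-pyran-2-one | O=C1OC=C(Br)C=C1Br | intermediate
16 | 4,7-dibromo-5-(3,5-dibromo-2-methoxyphenoxy)-6-(4,4,5,5-tetramethyl-1,3,2-dioxaborolan-2-yl)-2-oxabicyclo[2.2.2]octa-5,7-dien-3-one (racemic) | BrC12C(=O)OC(C(Br)=C1)C(B3OC(C)(C)C(C)(C)O3)=C2Oc4cc(Br)cc(Br)c4OC | intermediate
17 | 2-[3,5-dibromo-2-(3,5-dibromo-2-methoxyphenoxy)phenyl]-4,4,5,5-tetramethyl-1,3,2-dioxaborolane | COc1c(Br)cc(Br)cc1Oc1c(Br)cc(Br)cc1B1OC(C)(C)C(C)(C)O1 | intermediate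
18 | 3,5-dibromo-2-(3,5-dibromo-2-methoxyphenoxy)phenol | COc1c(Br)cc(Br)cc1Oc1c(O)cc(Br)cc1Br | target

Total step count: 8. Longest linear sequence: 7 steps (steps 1, 2, 3, 4, 5, 7, 8 from 1); the pyrone branch (step 6) joins at step 7.

Steps most likely to fail

Step 7. The cycloaddition may be too slow at temperatures the ynol ether boronate tolerates, so that oligomerisation or protodeboronation of 13 wins, or part of the material may add in the reverse orientation. The fallback gives up the cycloaddition and sets out from phenol 4. Nucleophilic aromatic substitution on commercially available 3,5-dibromo-2-fluorobenzaldehyde (O=Cc1cc(Br)cc(Br)c1F; K2CO3, DMF, 80 °C), whose ortho-formyl group activates the C–F bond, should give 3,5-dibromo-2-(3,5-dibromo-2-methoxyphenoxy)benzaldehyde F1. Baeyer–Villiger oxidation (mCPBA, CH2Cl2) to 3,5-dibromo-2-(3,5-dibromo-2-methoxyphenoxy)phenyl formate F2 and methanolysis (K2CO3, MeOH) come back to the route at the target 18. The ether oxygen is still formed without a metal-mediated coupling.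

Step 5. HCl may add across the electron-rich triple bond, or boron may be lost hydrolytically, while the borate complex is broken up and 13 is isolated. The fallback sets out from 8 and generates acetylide 11 as before, but quenches it with chlorobis(diisopropylamino)borane (CC(C)N(C(C)C)B(Cl)N(C(C)C)C(C)C) instead of 9. Substitution at boron should give 1-[(3,5-dibromo-2-methoxyphenoxy)ethynyl]-N,N,N',N'-tetraisopropylboranediamine F3 with no acid at any stage. Exchange of both amino groups with pinacol (toluene, rt to 60 °C, amine removed in vacuo) comes back to the route at 13.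

Step 3. The hindered and rather acidic phenol may be vinylated only slowly, or the iridium catalyst may be consumed by insertion into a C–Br bond, so that conversion stalls. The fallback sets out from phenol 4 and uses no transition metal. Alkylation with an excess of 1,2-dibromoethane (BrCCBr; K2CO3, MeCN, reflux) should give 1,5-dibromo-3-(2-bromoethoxy)-2-methoxybenzene F4. Dehydrobromination of this primary bromide with KOC(CH3)3 (THF, 0 °C → rt), the classical preparation of aryl vinyl ethers, comes back to the route at 6.

Further compounds
F1 | step 7 | 3,5-dibromo-2-(3,5-dibromo-2-methoxyphenoxy)benzaldehyde | COc1c(Br)cc(Br)cc1Oc1c(Br)cc(Br)cc1C=O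
F2 | step 7 | 3,5-dibromo-2-(3,5-dibromo-2-methoxyphenoxy)phenyl formate | COc1c(Br)cc(Br)cc1Oc1c(Br)cc(Br)cc1OC=O
F3 | step 5 | 1-[(3,5-dibromo-2-methoxyphenoxy)ethynyl]-N,N,N',N'-tetraisopropylboranediamine | COc1c(Br)cc(Br)cc1OC#CB(N(C(C)C)C(C)C)N(C(C)C)C(C)C
F4 | step 3 | 1,5-dibromo-3-(2-bromoethoxy)-2-methoxybenzene | COc1c(Br)cc(Br)cc1OCCBr
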